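If a flask loses its target by meeting reagent, the concentration to follow is that of the reagent, [R]. The runs pointed that way. In the noon run, with surplus reagent, target fell from 50.4 % at 0.833 d to 17.4 % at 2.50 d, while in the dawn run it went only from 52.8 % at 2.50 d to 46.9 % at 6.00 d.

| flask | substrate | reagent | catalyst | remark | time |
|---|---|---|---|---|---|
| summer | 10 mM | 2 equiv | 10 mol% | run made earlier |  |
| dawn | 10 mM | 1.3 equiv | 10 mol% | run made earlier |  |
| noon | 10 mM | 3 equiv | 10 mol% | run made earlier |  |
| winter | 5 mM | 2 equiv | 10 mol% | run made earlier |  |
| Wednesday's | 10 mM (fed, over 3.0 d) | 2.00 equiv | 10 mol% | all else is in the flask from the start; the feed brings no volume worth counting | 5.0 d |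
| Friday's | 10 mM (fed, over 20 h) | 2.00 equiv | 10 mol% | all else is in the flask from the start; the feed brings no volume worth counting | 5.0 d |
| Monday's | 10 mM | 2.00 equiv | 10 mol% | everything together at the start | 5.0 d |
| Thursday's | 10 mM | 2.00 equiv (fed, over 3.0 d) | 10 mol% | all else is in the flask from the start; the feed brings no volume worth counting | 5.0 d |

- summer (time / d: target / %, substrate / %): 0.417: 57.5, 29.7; 0.833: 59.8, 11.7; 1.25: 55.4, 4.7; 1.67: 49.9, 2.9; 2.00: 43.7, 1.9; 2.50: 38.8, 3.1; 3.00: 35.5, 0
- dawn (time / d: target / %, substrate / %): 0.333: 41.8, 51.4; 0.833: 53.8, 28.4; 1.67: 56.2, 13.2; 2.50: 52.8, 7.9; 4.00: 51.4, 5.1; 5.00: 46.8, 3.6; 6.00: 46.9, 0.6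
- noon (time / d: target / %, substrate / %): 0.333: 60.3, 19.3; 0.833: 50.4, 1.4; 1.67: 29.2, 0; 2.50: 17.4, 0.7; 4.00: 9.3, 0; 5.00: 3.6, 0; 6.00: 4.5, 1.4
- winter (time / d: target / %, substrate / %): 0.500: 31.0, 63.4; 0.833: 42.5, 49.0; 1.67: 55.6, 29.0; 3.00: 56.7, 13.2; 6.00: 48.1, 4.0

(readings scatter by 1 percentage point)

1. the best flask by amount of target, in percent of the substrate charged; "all alike" if 1.5 percentage points covers them all (Wednesday's / Friday's / Monday's / Thursday's / all alike)
2. amount of target at the end, in percent of the substrate charged, Wednesday's
3. amount of target at the end, in percent of the substrate charged, Friday's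
4. amount of target at the end, in percent of the substrate charged, Monday's
5. amount of target at the end, in percent of the substrate charged, Thursday's

- what was read earlier has a scatter of 1 percentage point, one standard deviation

I took the loss as pseudo-first-order: target's fractional loss per day is κ[R], where κ is the loss constant per mM of reagent. I assumed each substrate spends one reagent and each target lost spends another, so [R] is the surplus plus target, which averaged 13.4 mM over that noon stretch. The reading gave κ = 0.0476 mM⁻¹ d⁻¹.

At the charge asked, the surplus on that assumption is nil, so as a rough estimate I set [R] equal to the target concentration [T], with 1/[T] climbing by κ each day. That gave me two extreme versions. In the first, the summer peak of 59.8 % stands from 0.833 d and decays until 5.0 d, which gave 27.3 %. In the second, that same peak stands untouched until the slow feed ends at 3.0 d, which gave 38.1 %, more than the first. I put Monday's and Friday's near the lower figure. Wednesday's and Thursday's went between the two, since target made during a feed still meets reagent.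

The forecast gave 29.5 % for Wednesday's, 24 % for Friday's, 23 % for Monday's and 33 % for Thursday's, and chose Thursday's: “reagent arrives late, so less time is spent over-reacting”. Its Monday's figure lay below my lower one.

The flasks gave 31.4 % for Wednesday's, 26.0 % for Friday's, 24.1 % for Monday's and 29.1 % for Thursday's, so Wednesday's led, not the forecast's choice. Monday's ended below my lower figure, and at 5.00 d its reagent stood at 3.46 mM, more than its target at 2.41 mM, so my [R] = [T] did not hold there.

    substrate + reagent + catalyst → catalyst + target (k = 8090 M⁻² h⁻¹)
    substrate + target → side product (k = 0.876 M⁻¹ h⁻¹)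
    reagent + catalyst + target → catalyst + over-reaction product (k = 2100 M⁻² h⁻¹)

From 3.00 d to 5.00 d, κ times mean reagent times mean target times the days gave 20.1 % of over-reaction product for Wednesday's, and the flask made 21 percentage points. For Thursday's the same sum gave 25.9 % against 26 points. Taking the over-reaction step away turned the lead of Wednesday's over Monday's most, from 7.2 points to −0.12 points.

All runs stem from a simulated flask with made-up constants; the scatter is artificial.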